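The data are calculated for an exercise; noise was put on by code.

Slowness would be the plain reading of a south flask whose target readings average 22.8% from 8.00 h to 40.0 h, but the runs speak against it.

all flasks: precatalyst 2.5 mol%
- south: starting material 0.44 M; second substrate 1 equiv; partner 1.2 equiv; capture agent 0.022 M; temperature 25 °C; the very flask that is asked about, followed so far
- south-west: starting material 0.22 M; second substrate 1 equiv; partner 1.2 equiv; capture agent 0.022 M; temperature 31 °C; run made earlier
- flask: starting material 0.44 M; second substrate 1.00 equiv; partner 1.20 equiv; capture agent 0.0220 M; temperature 25 °C; time 2.0 d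

south run (percent of the starting material charged)

| time / h | target / % | starting material / % |
|---|---|---|
| 8.00 | 21.2 | 79.6 |
| 15.0 | 22.6 | 78.5 |
| 25.0 | 21.0 | 76.3 |
| 30.0 | 25.1 | 78.1 |
| 40.0 | 24.2 | 78.2 |

south-west run (percent of the starting material charged)

| time / min | target / % | starting material / % |
|---|---|---|
| 10.0 | 0.5 | 101.2 |
| 25.0 | 1.5 | 99.7 |
| 50.0 | 2.1 | 98.4 |
| 80.0 | 3.2 | 94.6 |
| 120 | 6.0 | 97.2 |

(standard deviation of a reading: 1 percentage point)

- ash: change nothing and wait 50 h more
- elm: at 2.0 d add partner, 50.0% of the amount charged, then wait 50 h
- maple: at 2.0 d add precatalyst, 100% of the amount charged, then wait 50 h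
- oak: at 2.0 d raise the temperature by 25 K, then wait 50 h

1. target, in percent of the starting material first charged, at 2.0 d
2. the option that brings most further target ("none" if no option brings more than 2 percentage points) (ash / elm / maple / oak / none)
3. target present, in percent of the starting material first charged, after elm
4. target present, in percent of the starting material first charged, after oak

- the volume of additions can be left aside
- a reading or a percentage of target counts all its forms, free or not

The first instants are read from the south-west run, at 0.22 M and 31 °C, where target grows evenly to 6.0% in 120 min. At that pace, taken as a rough guide for the south flask although concentration and temperature differ, 22.8% takes 7.61 h, close to the 8.00 h of the first south reading, which is 21.2%.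

The middle of the south run covers 32.0 h, which is 4.20 times that span. Yet target moves by 3 percentage points against a scatter of 1 point per reading, and starting material holds near 78.1%. So the south flask has stopped with material still in it.

The end calls for a count. The precatalyst charge is 0.0110 M and the target made is 0.100 M. The south readings therefore give 9.13 as the turnover number, target made per catalyst charged before the flask stops. The capture agent stands at twice the catalyst charge, so it can hold that catalyst. The readings do not separate this from an equilibrium, but the reckoning here commits to lost catalyst.

On this reckoning, waiting, more partner and heat each leave about 22.8% after 50 h more, while a fresh dose of precatalyst is the one option that brings new catalyst. At the same count, that dose brings 23 points.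

The forecast gives 23%, names elm as best with 27.5%, puts oak at 13%, and holds that “extra precatalyst does nothing”, so it agrees with this reckoning on the present amount and parts from it on the options.

The flask gives 22.1% at 2.0 d. The best option is maple, with 7.6 points more target, while elm leaves 22.1% and oak 22.1%.

    starting material + free catalyst ⇌ catalyst intermediate A (K = 4.20 M⁻¹, k = 46.0 M⁻¹ min⁻¹, Ea = 52.0 kJ mol⁻¹, ΔH = −15.0 kJ mol⁻¹)
    partner + catalyst intermediate A → free catalyst + target (k = 0.560 M⁻¹ min⁻¹, Ea = 52.0 kJ mol⁻¹)
    second substrate + free catalyst ⇌ catalyst intermediate B (K = 66.0 M⁻¹, k = 2.60 M⁻¹ min⁻¹, Ea = 60.0 kJ mol⁻¹, ΔH = −1.00 kJ mol⁻¹)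
    partner + catalyst intermediate B → free catalyst + second product (k = 2.90 M⁻¹ min⁻¹, Ea = 68.0 kJ mol⁻¹)
    catalyst intermediate B + capture agent → trapped intermediate (k = 2.70 M⁻¹ min⁻¹, Ea = 45.0 kJ mol⁻¹)
    free catalyst + target ⇌ idle complex (K = 2.20 M⁻¹, k = 0.0810 M⁻¹ min⁻¹, Ea = 75.0 kJ mol⁻¹, ΔH = 0 kJ mol⁻¹)
    partner + precatalyst → free catalyst + spent reagent (k = 0.0410 M⁻¹ min⁻¹, Ea = 55.0 kJ mol⁻¹)
    (constants at 25 °C)

At 1.79 h, catalyst intermediate B goes on with partner 22 times as fast as it goes to capture agent. At 48.0 h the flask holds 0.238 M of second product, which is 21.6 times the catalyst charged, with trapped intermediate at 100% of the catalyst. Of the 23 points reckoned for a fresh dose, maple brings 7.6 points. In a neighbouring flask with 2.50 times the capture agent, target per catalyst charged comes to 4.57, half of the count of 9.13.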